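Everything rests on cutting ring A at two neighbouring atoms at once: the C4a–C4 bond to the pyranone carbonyl and the C5–O bond of the chelated phenol. This vicinal acyl/hydroxyl pair on ring A, with the C8a oxygen beside it, is read as the imprint of an aryne. In one operation a benzyne bearing three contiguous oxygens inserts formally into the carboxyl C–O bond of benzyloxyacetic acid, oxygen landing on C5 and acyl carbon on C4a under the direction of the C8a OMOM group; the acid also brings C3 with its oxygen masked. The aryne is released from an ortho-silylaryl triflate carrying OMe (C7) and OMOM groups (C8, C8a).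

Key step: step 5

Remark on the chemistry: benzene numbering is used up to compound 8 and flavone numbering (O1, C2 to C8a) for positions from step 5 on. The triflate carbon of 8 becomes C4a and the silyl carbon becomes C5. The target has no stereocentre. Compounds 14, 15, F3 and F4 carry centres that are labile or are erased later, so they are racemic or mixtures and are drawn without descriptors.

Step 1
Reactants: 1 2,3-dihydroxy-4-methoxybenzaldehyde
Product: 2 4-methoxy-2,3-bis(methoxymethoxy)benzaldehyde
Conditions: MOMCl (3 equiv), iPr2NEt (4 equiv), CH2Cl2, 0 °C to rt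
Reagents that add atoms: chloromethyl methyl ether (MOMCl), COCCl
Why: Williamson-type O-alkylation with the highly electrophilic chloromethyl ether caps both catechol hydroxyls, the excess of reagent and base overcoming the hydrogen bond between the C2 hydroxyl and the aldehyde, which itself is untouched.

Step 2
Reactants: 2 4-methoxy-2,3-bis(methoxymethoxy)benzaldehyde
Product: 4 4-methoxy-2,3-bis(methoxymethoxy)phenol, via aryl formate 3 (not isolated)
Conditions: mCPBA (1.3 equiv), CH2Cl2, 0 °C to rt; NaHCO3 wash; then K2CO3 (cat), MeOH, rt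
Reagents that add atoms: 3-chloroperoxybenzoic acid (mCPBA), O=C(OO)c1cccc(Cl)c1
Why: Baeyer–Villiger oxidation in its Dakin sense, chosen as the peracid variant because no free ortho or para hydroxyl is present: the very electron-rich aryl group migrates in preference to hydride, and the formate is removed by mild transesterification that leaves the base-stable MOM acetals intact.

Step 3
Reactants: 4 4-methoxy-2,3-bis(methoxymethoxy)phenol
Product: 5 6-bromo-4-methoxy-2,3-bis(methoxymethoxy)phenol
Conditions: NBS (1.0 equiv), iPr2NH (10 mol%), CH2Cl2, −20 to 0 °C, dark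
Reagents that add atoms: N-bromosuccinimide (NBS), O=C1CCC(=O)N1Br
Why: Electrophilic aromatic bromination governed by the free phenol, the strongest donor on the ring: its para position carries OMe and one ortho position OMOM, so the amine-mediated delivery of bromine from NBS should go to the single open ortho carbon C6 (4-methoxyphenol itself brominates next to OH), and the neutral medium spares the acetals.

Step 4
Reactants: 5 6-bromo-4-methoxy-2,3-bis(methoxymethoxy)phenol
Product: 8 4-methoxy-2,3-bis(methoxymethoxy)-6-(trimethylsilyl)phenyl trifluoromethanesulfonate, via aryl trimethylsilyl ether 6 (not isolated), via lithium silylphenoxide 7 (not isolated)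
Conditions: HN(SiMe3)2, THF, reflux, evaporate; n-BuLi (1.1 equiv), THF, −90 to −78 °C; then Tf2O (1.2 equiv), −78 °C
Reagents that add atoms: hexamethyldisilazane, C[Si](C)(C)N[Si](C)(C)C; trifluoromethanesulfonic anhydride (Tf2O), O=S(=O)(OS(=O)(=O)C(F)(F)F)C(F)(F)F
Why: Standard one-flask preparation of an ortho-silylaryl triflate: O-silylation, bromine–lithium exchange that outruns any deprotonation, retro-Brook 1,3-shift of silicon from oxygen to the metalated carbon driven by formation of the lithium phenoxide, and O-sulfonylation of that phenoxide at low temperature, where MOM ethers are inert.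

Step 5
Reactants: 8 4-methoxy-2,3-bis(methoxymethoxy)-6-(trimethylsilyl)phenyl trifluoromethanesulfonate; 9 benzyloxyacetic acid
Product: 11 2-(benzyloxy)-1-[6-hydroxy-4-methoxy-2,3-bis(methoxymethoxy)phenyl]ethan-1-one, via trioxygenated benzyne 10 (not isolated)
Conditions: CsF (4 equiv), 9 (1.2 equiv), THF, 125 °C, sealed tube
Reagents that add atoms: none
Why: Fluoride removes the silyl group of 8 and triflate departs, giving benzyne 10, whose strained bond joins the future C4a (former triflate carbon) and C5 (former silyl carbon). The σ-withdrawing OMOM oxygen on C8a polarises and distorts this bond so that the caesium carboxylate of 9 adds through oxygen at C5, meta to that group, leaving the aryl anion on C4a next to it; the weak opposing pull of the C7 methoxy group is offset by the C8 OMOM group. The anion then attacks its own ester carbonyl through a four-membered alkoxide that opens to the C5 phenoxide and the C4a ketone (an anionic Fries-type 1,3-acyl shift), so the C5–O and C4a–C4 bonds are formed in one flask. The closest known reaction type is the fluoride-triggered formal insertion of arynes into the C–O bond of carboxylic acids, which gives ortho-hydroxyaryl ketones. No ring remains closed in the product and no stereocentre is created, so neither a closure mode nor facial control is at stake. The step needs regioselectivity, secured by the C8a OMOM group, and acyl shift ahead of protonation of the aryl anion, favoured by hot THF and excess CsF, which hold 9 as its carboxylate; acetals, ethers and the benzyl group are inert to these conditions.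

Step 6
Reactants: 11 2-(benzyloxy)-1-[6-hydroxy-4-methoxy-2,3-bis(methoxymethoxy)phenyl]ethan-1-one
Product: 12 2-(benzyloxy)-1-[6-(benzyloxy)-4-methoxy-2,3-bis(methoxymethoxy)phenyl]ethan-1-one
Conditions: BnBr (1.3 equiv), K2CO3 (2 equiv), DMF, 60 °C
Reagents that add atoms: benzyl bromide, BrCc1ccccc1
Why: Williamson etherification in which K2CO3 in DMF ionises only the phenol (far more acidic than the ketone α-CH2) and warming breaks its chelate to the carbonyl, so that the C5 oxygen is barred from the later ring closure.

Step 7
Reactants: 12 2-(benzyloxy)-1-[6-(benzyloxy)-4-methoxy-2,3-bis(methoxymethoxy)phenyl]ethan-1-one; 13 benzoyl chloride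
Product: 14 2-(benzyloxy)-1-[6-(benzyloxy)-4-methoxy-2,3-bis(methoxymethoxy)phenyl]-3-phenylpropane-1,3-dione
Conditions: LiN(SiMe3)2 (2.2 equiv), THF, −78 °C; 13 (1.1 equiv), −78 to −20 °C; aq NH4Cl
Reagents that add atoms: none
Why: Crossed Claisen-type C-acylation of the chelated lithium enolate of an α-alkoxy ketone with an acid chloride, the second equivalent of base absorbing the more acidic β-diketone as it forms and any enol benzoate serving as acyl donor to remaining enolate; the new centre (future C3) is labile and is erased in the next step.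

Step 8
Reactants: 14 2-(benzyloxy)-1-[6-(benzyloxy)-4-methoxy-2,3-bis(methoxymethoxy)phenyl]-3-phenylpropane-1,3-dione
Product: 16 3,5-bis(benzyloxy)-8-hydroxy-7-methoxy-2-phenyl-4H-chromen-4-one, via catechol diketone 15 (not isolated)
Conditions: conc HCl (cat), MeOH–THF, 60 °C
Reagents that add atoms: none
Why: Acid-catalysed acetal exchange frees the C8 and C8a phenols, and only the C8a hydroxyl can reach the benzoyl carbonyl (6-exo-trig hemiketalisation, then loss of water), the classical cyclodehydration of ortho-hydroxyaryl β-diketones to flavones, while the benzyl ether on C5 rules out the isomeric closure and any Wessely–Moser scrambling.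

Step 9
Reactants: 16 3,5-bis(benzyloxy)-8-hydroxy-7-methoxy-2-phenyl-4H-chromen-4-one; 17 butanoyl chloride
Product: 18 3,5-bis(benzyloxy)-7-methoxy-4-oxo-2-phenyl-4H-chromen-8-yl butanoate
Conditions: 17 (1.2 equiv), Et3N (1.5 equiv), DMAP (5 mol%), CH2Cl2, 0 °C to rt
Reagents that add atoms: none
Why: DMAP-catalysed esterification of the only free hydroxyl group in 16, so that no site selectivity is required.

Step 10
Reactants: 18 3,5-bis(benzyloxy)-7-methoxy-4-oxo-2-phenyl-4H-chromen-8-yl butanoate
Product: 19 3,5-dihydroxy-7-methoxy-4-oxo-2-phenyl-4H-chromen-8-yl butanoate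
Conditions: H2 (1 atm), 10% Pd/C, EtOAc–THF, rt
Reagents that add atoms: none
Why: Catalytic hydrogenolysis cleaves both benzylic C–O bonds, whereas the aryl butanoate, the methyl ether and the tetrasubstituted conjugated C2=C3 bond are inert under one atmosphere of hydrogen, the aprotic solvent excludes transesterification, and no free hydroxyl flanks C8, so the acyl group cannot migrate.

Compound list
1 | 2,3-dihydroxy-4-methoxybenzaldehyde | COc1ccc(C=O)c(O)c1O | starting material
2 | 4-methoxy-2,3-bis(methoxymethoxy)benzaldehyde | COCOc1c(C=O)ccc(OC)c1OCOC | intermediate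
3 | 4-methoxy-2,3-bis(methoxymethoxy)phenyl formate | O=COc1ccc(OC)c(OCOC)c1OCOC | intermediate
4 | 4-methoxy-2,3-bis(methoxymethoxy)phenol | Oc1ccc(OC)c(OCOC)c1OCOC | intermediate
5 | 6-bromo-4-methoxy-2,3-bis(methoxymethoxy)phenol | Oc1c(Br)cc(OC)c(OCOC)c1OCOC | intermediate
6 | [6-bromo-4-methoxy-2,3-bis(methoxymethoxy)phenoxy]trimethylsilane | C[Si](C)(C)Oc1c(Br)cc(OC)c(OCOC)c1OCOC | intermediate
7 | lithium 4-methoxy-2,3-bis(methoxymethoxy)-6-(trimethylsilyl)phenolate | [Li+].[O-]c1c([Si](C)(C)C)cc(OC)c(OCOC)c1OCOC | intermediate
8 | 4-methoxy-2,3-bis(methoxymethoxy)-6-(trimethylsilyl)phenyl trifluoromethanesulfonate | C[Si](C)(C)c1cc(OC)c(OCOC)c(OCOC)c1OS(=O)(=O)C(F)(F)F | intermediate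
9 | benzyloxyacetic acid | OC(=O)COCc1ccccc1 | starting material
10 | 5-methoxy-3,4-bis(methoxymethoxy)benzyne (1,2-didehydrobenzene) | C1#CC(OCOC)=C(OCOC)C(OC)=C1 | intermediate
11 | 2-(benzyloxy)-1-[6-hydroxy-4-methoxy-2,3-bis(methoxymethoxy)phenyl]ethan-1-one | O=C(COCc1ccccc1)c1c(O)cc(OC)c(OCOC)c1OCOC | intermediate
12 | 2-(benzyloxy)-1-[6-(benzyloxy)-4-methoxy-2,3-bis(methoxymethoxy)phenyl]ethan-1-one | O=C(COCc1ccccc1)c1c(OCc2ccccc2)cc(OC)c(OCOC)c1OCOC | intermediate
13 | benzoyl chloride | O=C(Cl)c1ccccc1 | starting material
14 | 2-(benzyloxy)-1-[6-(benzyloxy)-4-methoxy-2,3-bis(methoxymethoxy)phenyl]-3-phenylpropane-1,3-dione (racemic, keto form drawn) | O=C(c1ccccc1)C(OCc1ccccc1)C(=O)c1c(OCc2ccccc2)cc(OC)c(OCOC)c1OCOC | intermediate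
15 | 2-(benzyloxy)-1-[6-(benzyloxy)-2,3-dihydroxy-4-methoxyphenyl]-3-phenylpropane-1,3-dione (racemic, keto form drawn) | O=C(c1ccccc1)C(OCc1ccccc1)C(=O)c1c(OCc2ccccc2)cc(OC)c(O)c1O | intermediate
16 | 3,5-bis(benzyloxy)-8-hydroxy-7-methoxy-2-phenyl-4H-chromen-4-one | COc1cc(OCc2ccccc2)c2c(=O)c(OCc3ccccc3)c(-c3ccccc3)oc2c1O | intermediate
17 | butanoyl chloride | CCCC(Cl)=O | starting material
18 | 3,5-bis(benzyloxy)-7-methoxy-4-oxo-2-phenyl-4H-chromen-8-yl butanoate | CCCC(=O)Oc1c(OC)cc(OCc2ccccc2)c2c(=O)c(OCc3ccccc3)c(-c3ccccc3)oc12 | intermediate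
19 | 3,5-dihydroxy-7-methoxy-4-oxo-2-phenyl-4H-chromen-8-yl butanoate | CCCC(=O)Oc1c(OC)cc(O)c2c(=O)c(O)c(-c3ccccc3)oc12 | target

Total step count: 10
Longest linear sequence: 10 steps (1 to 19); 9, 13 and 17 are purchased.

Steps most likely to fail

Step 5. Three things may go wrong. The C4a aryl anion may be protonated before the acyl shift, which ends in plain O-arylation. The product phenoxide may be arylated further by a second aryne. The α-alkoxy ketone may condense with itself under base at 125 °C. The fallback sets out from 8 and separates the two carbon–carbon bond formations. Benzyne 10 is generated with CsF in DMF, which serves as solvent and reactant with no proton source present. The aryne inserts formally into the formamide C=O bond with the same orientation. Aqueous work-up should then hydrolyse the adduct to 6-hydroxy-4-methoxy-2,3-bis(methoxymethoxy)benzaldehyde F1. Benzylation (BnBr, K2CO3, DMF) should give 6-(benzyloxy)-4-methoxy-2,3-bis(methoxymethoxy)benzaldehyde F2. Addition of BnOCH2Li (from Bu3SnCH2OBn and n-BuLi, THF, −78 °C) should give racemic 2-(benzyloxy)-1-[6-(benzyloxy)-4-methoxy-2,3-bis(methoxymethoxy)phenyl]ethan-1-ol F3. Oxidation with Dess–Martin periodinane comes back to the route at 12.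

Step 7. O-acylation of the enolate may compete, the diketone may be acylated twice, or the hindered di-ortho-substituted aryl ketone enolate may react sluggishly. The fallback sets out from 12 and replaces acylation by aldol addition and oxidation. The lithium enolate (LiN(SiMe3)2, THF, −78 °C) is added to benzaldehyde. This should give 2-(benzyloxy)-1-[6-(benzyloxy)-4-methoxy-2,3-bis(methoxymethoxy)phenyl]-3-hydroxy-3-phenylpropan-1-one F4 as an inconsequential mixture of diastereomers. Dess–Martin oxidation comes back to the route at 14.

Step 3. NBS may oxidise the hydroquinone monoether ring to a quinone, bromine may enter next to the methoxy group, or traces of acid may remove a MOM group. The fallback sets out from 4 and installs silicon by directed ortho-metalation in place of halogenation.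
- Carbamoylation (ClC(O)NEt2, NaH, THF) should give 4-methoxy-2,3-bis(methoxymethoxy)phenyl N,N-diethylcarbamate F5.
- s-BuLi/TMEDA (THF, −78 °C) lithiates the only C–H next to the carbamate, and a Me3SiCl quench should give 4-methoxy-2,3-bis(methoxymethoxy)-6-(trimethylsilyl)phenyl N,N-diethylcarbamate F6.
- LiAlH4 in THF cleaves the carbamate to 4-methoxy-2,3-bis(methoxymethoxy)-6-(trimethylsilyl)phenol F7.
- Deprotonation with n-BuLi comes back to the route at 7, which Tf2O converts into 8 as in step 4.

Further compounds
F1 | step 5 | 6-hydroxy-4-methoxy-2,3-bis(methoxymethoxy)benzaldehyde | O=Cc1c(O)cc(OC)c(OCOC)c1OCOC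
F2 | step 5 | 6-(benzyloxy)-4-methoxy-2,3-bis(methoxymethoxy)benzaldehyde | O=Cc1c(OCc2ccccc2)cc(OC)c(OCOC)c1OCOC
F3 | step 5 | 2-(benzyloxy)-1-[6-(benzyloxy)-4-methoxy-2,3-bis(methoxymethoxy)phenyl]ethan-1-ol (racemic) | OC(COCc1ccccc1)c1c(OCc2ccccc2)cc(OC)c(OCOC)c1OCOC
F4 | step 7 | 2-(benzyloxy)-1-[6-(benzyloxy)-4-methoxy-2,3-bis(methoxymethoxy)phenyl]-3-hydroxy-3-phenylpropan-1-one (mixture of diastereomers) | OC(c1ccccc1)C(OCc1ccccc1)C(=O)c1c(OCc2ccccc2)cc(OC)c(OCOC)c1OCOC
F5 | step 3 | 4-methoxy-2,3-bis(methoxymethoxy)phenyl N,N-diethylcarbamate | CCN(CC)C(=O)Oc1ccc(OC)c(OCOC)c1OCOC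
F6 | step 3 | 4-methoxy-2,3-bis(methoxymethoxy)-6-(trimethylsilyl)phenyl N,N-diethylcarbamate | CCN(CC)C(=O)Oc1c([Si](C)(C)C)cc(OC)c(OCOC)c1OCOC
F7 | step 3 | 4-methoxy-2,3-bis(methoxymethoxy)-6-(trimethylsilyl)phenol | Oc1c([Si](C)(C)C)cc(OC)c(OCOC)c1OCOC
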